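Assumption: jaspaquinol has no stereocentre, so "single enantiomer" is read as the single (2E,6E) geometric isomer. Chain numbering: C1′ is the benzylic CH2 and C9′ is the CH2 on the cyclohexene.

## Retrosynthetic overview

1. Key cut in mid-chain at C5′(sp3)–C6′(sp2): Ni-mediated radical cross-electrophile coupling of E-vinyl iodide 6 (ring half) with homoallylic bromide 9 (free hydroquinone half). No protecting groups are used.
2. 6 comes from syn-methylalumination/iodination of alkyne 5. 5 comes from a second radical sp2–sp3 coupling, at the hindered C9′–C10′ bond, of enol triflate 3 with 4-bromobut-1-yne.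
3. 3 comes from 2-methylcyclohexanone by two enolate methylations and O-triflation.
4. 9 comes from Friedel–Crafts allylation of hydroquinone with allylic alcohol 7. 7 comes from the same bromobutyne by methylalumination/formaldehyde.
5. No ring is built: the cyclohexene and the arene both arrive intact. Both E-olefins are set by syn-carboalumination.

## Route

**Step 1**
Reactants: 1, 2-methylcyclohexanone (racemic)
Product: 2, 2,2,6-trimethylcyclohexanone (racemic)
Conditions: LDA (1.05 equiv), THF, −78 °C; MeI (1.1 equiv), to 0 °C; recool; LDA (1.15 equiv), −78 to 0 °C; MeI (1.5 equiv), to rt (one pot, two cycles)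
Reagents that add atoms: iodomethane, CI (two CH3)
Why: Lithium-enolate C-methylation run twice converges on the same 2,2,6-trimethyl ketone whichever α-carbon is methylated first, a third deprotonation at the hindered methine is slow, any tetramethyl by-product has no α-H and is purged in Step 2, and the racemic C6 centre is erased in Step 2.

**Step 2**
Reactants: 2, 2,2,6-trimethylcyclohexanone
Product: 3, 2,6,6-trimethylcyclohex-1-en-1-yl trifluoromethanesulfonate
Conditions: LDA (1.2 equiv), THF, −78 to 0 °C, 2 h; PhNTf2 (1.2 equiv), 0 °C to rt
Reagents that add atoms: N-phenylbis(trifluoromethanesulfonimide), O=S(=O)(N(c1ccccc1)S(=O)(=O)C(F)(F)F)C(F)(F)F (adds SO2CF3)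
Why: Enol triflate synthesis in which only one α-C–H remains, so enolisation is regiospecific and O-sulfonylation fixes the tetrasubstituted ring alkene in its final position.

**Step 3**
Reactants: 3, enol triflate; 4, 4-bromobut-1-yne
Product: 5, 2-(but-3-yn-1-yl)-1,3,3-trimethylcyclohex-1-ene
Conditions: NiBr2·glyme (10 mol %), 2,2′-bipyridine (12 mol %), Mn (3 equiv), NaI (1 equiv), DMA, 40 °C; 4 (2 equiv) added over 6 h
Reagents that add atoms: none
Why: In this Ni-catalysed reductive cross-electrophile coupling, Ni(0) inserts into C–OTf, Ni(I) abstracts halogen from the alkyl iodide formed in situ, the small but-3-ynyl radical (no geometry to lose) is captured at nickel rather than at the crowded carbon, reductive elimination from congested Ni(III) forms the hindered bond, and the unactivated terminal alkyne is a poor radical acceptor that slow addition keeps dilute.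

**Step 4**
Reactants: 5, ring alkyne
Product: 6, 2-[(3E)-4-iodo-3-methylbut-3-en-1-yl]-1,3,3-trimethylcyclohex-1-ene
Conditions: Me3Al (2.5 equiv), Cp2ZrCl2 (25 mol %), CH2Cl2, 0 °C to rt; then I2, THF, −30 to 0 °C
Reagents that add atoms: trimethylaluminium, C[Al](C)C (adds CH3); iodine, II (adds I)
Why: Negishi Zr-catalysed methylalumination adds Me–Al syn with Al at the terminus, iodinolysis proceeds with retention to set C6′=C7′ as E (typically ≥98:2), and the tetrasubstituted ring alkene is inert.

**Step 5**
Reactants: 4, 4-bromobut-1-yne
Product: 7, (2E)-5-bromo-3-methylpent-2-en-1-ol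
Conditions: Me3Al (2 equiv), Cp2ZrCl2 (20 mol %), CH2Cl2, 0 °C to rt; then (CH2O)n (5 equiv), 0 °C to rt; Rochelle salt work-up
Reagents that add atoms: trimethylaluminium, C[Al](C)C (adds CH3); formaldehyde (as paraformaldehyde), C=O (adds CH2OH)
Why: The same syn-methylalumination sets C2′=C3′ as E, the neutral alkenylalane adds directly to Al-activated formaldehyde with retention, and no n-BuLi "ate" activation is used, so the alkenyl carbon does not close onto the primary bromide to give a cyclobutene.

**Step 6**
Reactants: 7, bromo allylic alcohol; 8, hydroquinone (4 equiv)
Product: 9, 2-[(2E)-5-bromo-3-methylpent-2-en-1-yl]benzene-1,4-diol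
Conditions: BF3·OEt2 (0.5 equiv), 1,4-dioxane, rt, N2
Reagents that add atoms: none
Why: In this Friedel–Crafts allylation the four ring C–H positions are equivalent, so only one mono-adduct is possible, the arene attacks the primary terminus of the configurationally stable allyl cation with E retained, the primary bromide is inert, and excess hydroquinone with substoichiometric acid limits dialkylation and chroman closure.

**Step 7 (key step)**
Reactants: 6, E-vinyl iodide (1 equiv); 9, homoallylic bromide (1.5 equiv)
Product: 10, jaspaquinol, 2-[(2E,6E)-3,7-dimethyl-9-(2,6,6-trimethylcyclohex-1-en-1-yl)nona-2,6-dien-1-yl]benzene-1,4-diol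
Conditions: NiI2 (10 mol %), 2,2′-bipyridine (10 mol %), Mn (3 equiv), NaI (0.5 equiv), degassed DMA, 25 °C; aq. Na2S2O4 work-up
Reagents that add atoms: none
Why: In this Ni-catalysed radical alkenyl–alkyl cross-electrophile coupling, stereoretentive oxidative addition of 6 gives alkenyl–Ni(II), which traps the C5′ primary radical made by halogen abstraction from 9, and reductive elimination forms C5′–C6′ with both olefins kept E, because radical capture outruns the slow 3-exo closure onto the methyl-bearing C3′; Mn forms no protolysable alkyl-metal, and H-bonding of the phenols to DMA retards O–H to C• transfer, so the free hydroquinone is carried through.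

## Compound list

| No. | Name | SMILES | Role |
|---|---|---|---|
| 1 | 2-methylcyclohexanone (racemic) | CC1CCCCC1=O | starting material |
| 2 | 2,2,6-trimethylcyclohexanone (racemic) | CC1CCCC(C)(C)C1=O | intermediate |
| 3 | 2,6,6-trimethylcyclohex-1-en-1-yl triflate | CC1=C(OS(=O)(=O)C(F)(F)F)C(C)(C)CCC1 | intermediate |
| 4 | 4-bromobut-1-yne | C#CCCBr | starting material |
| 5 | 2-(but-3-yn-1-yl)-1,3,3-trimethylcyclohex-1-ene | CC1=C(CCC#C)C(C)(C)CCC1 | intermediate |
| 6 | 2-[(3E)-4-iodo-3-methylbut-3-en-1-yl]-1,3,3-trimethylcyclohex-1-ene | CC1=C(CC/C(C)=C/I)C(C)(C)CCC1 | intermediate |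
| 7 | (2E)-5-bromo-3-methylpent-2-en-1-ol | BrCC/C(C)=C/CO | intermediate |
| 8 | hydroquinone | Oc1ccc(O)cc1 | starting material |
| 9 | 2-[(2E)-5-bromo-3-methylpent-2-en-1-yl]benzene-1,4-diol | BrCC/C(C)=C/Cc1cc(O)ccc1O | intermediate |
| 10 | jaspaquinol | CC1=C(CC/C(C)=C/CC/C(C)=C/Cc2cc(O)ccc2O)C(C)(C)CCC1 | target |

## Step count

Total step count: 7.
Longest linear sequence: 5 (Steps 1, 2, 3, 4, 7). The second branch is Steps 5, 6, 7.

## Steps most likely to fail

1. **Step 3.** The tetrasubstituted triflate sits next to a quaternary carbon, so oxidative addition and radical capture may be slow. Idle Ni(0) may then oligomerise the terminal alkyne.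
   Fallback: abandon the reductive radical coupling at this bond. C-silylate 4, convert it to the homopropargylzinc reagent, join it to 3 by Pd-catalysed Negishi coupling, then remove the silyl group with K2CO3/MeOH to reach 5 (two extra steps).
2. **Step 7.** The free hydroquinone may quench the alkyl radical to give hydrodebromination. Diene homodimer from 6, or some E/Z erosion at C2′=C3′, may also appear.
   Fallback: change the bond order. Couple 6 with bromo alcohol 7, where no phenol is present, to give the (2E,6E)-C20 allylic alcohol. Introduce hydroquinone last by the BF3 Friedel–Crafts allylation. The step count is unchanged.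
3. **Step 6.** Conversion is usually modest for this type of allylation, with competing dialkylation, O-alkylation and acid-induced chroman closure.
   Fallback: form C1′–C2′ instead of Ar–C1′. Couple the alkenylalane from Step 5 directly with 2,5-dimethoxybenzyl chloride under Ni(0) catalysis; the chloride comes from hydroquinone by O-methylation and chloromethylation. Carry the dimethyl ether through the key coupling, then unmask at the end with CAN followed by Na2S2O4.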